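**Plan**

- Retrosynthesis: the three MOM ethers are removed last, the C2 hydrogen is taken back to a flavone, and ring C of the flavone is cut at C8a–O1, C4a–C4 and O1–C2 into an aryne and an arylpropiolic acid.
- Enabling feature (flavanone numbering): ring A joins ring C through C8a–O1 and C4a–C4 and carries the C5 oxygen next to C4a, which is the polarity of a 3-alkoxyaryne that takes an oxygen nucleophile at the distal carbon and an acyl group at the proximal one.
- Forward: rings A and B are bought (resorcinol, isovanillin). Resorcinol bis-MOM ether is geranylated at C2 by ortho-lithiation, oxygenated by C–H borylation/oxidation, then brominated, silyl-shifted and triflated to the aryne precursor. Isovanillin gives the propiolic acid in three steps.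
- Ring C is the only ring formed, in one operation, by aryne C–O insertion followed by 6-endo-dig closure.
- Stereochemistry: the E-alkene comes with geranyl bromide. C2 (S) is set by ligand-controlled copper hydride conjugate reduction of the flavone.

Key step: step 9

Assumption: (S)-DTBM-SEGPHOS is taken to deliver hydride to the face of C2 that gives the 2S series, by analogy with 3-substituted cyclohexenones; a test reduction decides, and the (R)-ligand is used if the sense is opposite.

Abbreviations: MOM = methoxymethyl; geranyl = (2E)-3,7-dimethylocta-2,6-dien-1-yl; dtbpy = 4,4'-di-tert-butyl-2,2'-bipyridine; flavanone numbering is used for ring positions.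

**Route**

Step 1
Reactants: 1 resorcinol
Product: 2 1,3-bis(methoxymethoxy)benzene
Conditions: MOMCl, iPr2NEt, CH2Cl2, 0 °C to rt
Reagents that add atoms: chloromethyl methyl ether, COCCl
Why: O-alkylation of both phenols (MOM ether formation) is routine and installs the two groups that later direct the ortho-lithiation.

Step 2
Reactants: 2 1,3-bis(methoxymethoxy)benzene; 3 geranyl bromide
Product: 5 2-geranyl-1,3-bis(methoxymethoxy)benzene, via aryllithium 4 (not isolated)
Conditions: n-BuLi, THF, 0 °C; then CuI (10 mol %), 3, −78 °C to rt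
Reagents that add atoms: none
Why: Directed ortho-metalation takes place at C2 between the two cooperating MOM ethers, and copper-assisted SN2 allylation of the aryllithium with the primary allylic bromide should give the linear product with the E geometry retained.

Step 3
Reactants: 5 2-geranyl-1,3-bis(methoxymethoxy)benzene
Product: 7 4-geranyl-3,5-bis(methoxymethoxy)phenol, via arylboronic pinacol ester 6 (not isolated)
Conditions: [Ir(OMe)(cod)]2 (1.5 mol %), dtbpy (3 mol %), B2pin2 (0.55 equiv), THF, 80 °C; then 30% aq H2O2, aq NaOH, 0 °C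
Reagents that add atoms: hydrogen peroxide, OO (the boron of 6 comes from B2pin2, CC1(C)OB(OC1(C)C)B1OC(C)(C)C(C)(C)O1, and is lost again)
Why: Sterically controlled iridium-catalysed aromatic C–H borylation of a 1,2,3-trisubstituted arene should occur only at the C–H flanked by two hydrogens, and basic peroxide oxidation of the boronate gives the symmetric phenol without epoxidising the trisubstituted alkenes.

Step 4
Reactants: 7 4-geranyl-3,5-bis(methoxymethoxy)phenol
Product: 8 2-bromo-4-geranyl-3,5-bis(methoxymethoxy)phenol
Conditions: NBS (1.0 equiv), CH2Cl2, −78 °C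
Reagents that add atoms: N-bromosuccinimide, O=C1CCC(=O)N1Br
Why: Electrophilic aromatic bromination of a phloroglucinol-type phenol with a blocked para position should be much faster at −78 °C than attack on the alkenes, and the two ortho positions are equivalent by symmetry.

Step 5
Reactants: 8 2-bromo-4-geranyl-3,5-bis(methoxymethoxy)phenol
Product: 11 4-geranyl-3,5-bis(methoxymethoxy)-2-(trimethylsilyl)phenyl trifluoromethanesulfonate, via aryl trimethylsilyl ether 9 (not isolated), via lithium 2-silylphenoxide 10 (not isolated)
Conditions: HMDS, THF, 65 °C, then evaporation; n-BuLi, THF, −100 °C; Tf2O, −100 to −78 °C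
Reagents that add atoms: hexamethyldisilazane, C[Si](C)(C)N[Si](C)(C)C; trifluoromethanesulfonic anhydride, O=S(=O)(OS(=O)(=O)C(F)(F)F)C(F)(F)F
Why: This is the standard ortho-silylaryl triflate sequence: O-silylation, bromine–lithium exchange that triggers the 1,3 O-to-C silyl shift (retro-Brook rearrangement), and O-triflation of the resulting phenoxide.

Step 6
Reactants: 12 isovanillin
Product: 13 4-methoxy-3-(methoxymethoxy)benzaldehyde
Conditions: MOMCl, iPr2NEt, CH2Cl2, 0 °C to rt
Reagents that add atoms: chloromethyl methyl ether, COCCl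
Why: MOM ether formation masks the phenol, which would otherwise add to the aryne, with the same group used on ring A.

Step 7
Reactants: 13 4-methoxy-3-(methoxymethoxy)benzaldehyde
Product: 14 4-ethynyl-1-methoxy-2-(methoxymethoxy)benzene
Conditions: dimethyl (1-diazo-2-oxopropyl)phosphonate, K2CO3, MeOH, 0 °C to rt
Reagents that add atoms: dimethyl (1-diazo-2-oxopropyl)phosphonate, COP(=O)(OC)C(=[N+]=[N-])C(C)=O
Why: Seyferth–Gilbert homologation with the Bestmann–Ohira reagent converts the aryl aldehyde to the terminal alkyne under mildly basic conditions that leave the MOM ether intact.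

Step 8
Reactants: 14 4-ethynyl-1-methoxy-2-(methoxymethoxy)benzene
Product: 16 3-[4-methoxy-3-(methoxymethoxy)phenyl]prop-2-ynoic acid, via lithium acetylide 15 (not isolated)
Conditions: n-BuLi, THF, −78 °C; CO2, −78 °C to rt; then 1 M aq HCl, 0 °C
Reagents that add atoms: carbon dioxide, O=C=O
Why: Deprotonation of the terminal alkyne and carboxylation of the lithium acetylide is a standard route to arylpropiolic acids, and brief cold acidification should spare the MOM ether.

Step 9
Reactants: 11 4-geranyl-3,5-bis(methoxymethoxy)-2-(trimethylsilyl)phenyl trifluoromethanesulfonate (1.5 equiv); 16 3-[4-methoxy-3-(methoxymethoxy)phenyl]prop-2-ynoic acid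
Product: 19 6-geranyl-4'-methoxy-5,7,3'-tris(methoxymethoxy)flavone, via aryne 17 (not isolated), via caesium 2-acylphenoxide 18 (not isolated)
Conditions: CsF (4 equiv), THF, 125 °C, sealed tube
Reagents that add atoms: none
Why: Fluoride removes the trimethylsilyl group and expels triflate to give aryne 17, whose C5 methoxymethoxy group polarises the strained bond so that the caesium carboxylate of 16 adds through oxygen at the distal carbon (future C8a), leaving the aryl anion at C4a. That anion attacks the ester carbonyl and the four-membered alkoxide opens to the ortho-acylphenoxide 18, a net insertion of the aryne into the C–O bond of the acid; this is the known aryne route from carboxylic acids to ortho-hydroxyaryl ketones and, with arylpropiolic acids, to flavones. The phenoxide then adds to the ynone β-carbon in a 6-endo-dig oxa-Michael closure of ring C, and the C3 carbanion takes back the proton released by the acid. No stereocentre is formed. The step needs carboxylate attack at C8a, secured by the inductive effect of the C5 alkoxy group and the lower hindrance at the carbon next to C8–H, and 6-endo over 5-exo closure, favoured in the aprotic medium because only conjugate attack gives a carbonyl-stabilised anion. Because the geranyl group sits para to the triflate oxygen of a symmetric phenol, it can only end up at C6.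

Step 10
Reactants: 19 6-geranyl-4'-methoxy-5,7,3'-tris(methoxymethoxy)flavone
Product: 21 (2S)-6-geranyl-4'-methoxy-5,7,3'-tris(methoxymethoxy)flavanone, via silyl enol ether 20 (not isolated)
Conditions: Cu(OAc)2·H2O (5 mol %), (S)-DTBM-SEGPHOS (5.5 mol %), (EtO)2MeSiH, toluene, 0 °C to rt; then AcOH, H2O, THF, 0 °C
Reagents that add atoms: none
Why: In this asymmetric copper hydride 1,4-reduction (conjugate hydrosilylation, established for 2-substituted chromones), the bisphosphine-ligated copper hydride delivers hydride to one face of C2, the enolate is held as silyl enol ether 20 until mild hydrolysis, and the isolated trisubstituted alkenes and MOM ethers should not react.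

Step 11
Reactants: 21 (2S)-6-geranyl-4'-methoxy-5,7,3'-tris(methoxymethoxy)flavanone
Product: 22 (2S)-6-geranyl-5,7,3'-trihydroxy-4'-methoxyflavanone (target)
Conditions: 3 M aq HCl, MeOH, 50 °C
Reagents that add atoms: none
Why: Acid-catalysed acetal cleavage in methanol removes all three MOM ethers; ring B (3'-OH, 4'-OMe) cannot open C2 through a para-quinone methide, so the stereocentre should hold, and the mild temperature limits cyclisation of the geranyl group onto the freed phenols.

**Compound list**

1 | resorcinol | Oc1cccc(O)c1 | starting material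
2 | 1,3-bis(methoxymethoxy)benzene | COCOc1cccc(OCOC)c1 | intermediate
3 | geranyl bromide | CC(C)=CCC/C(C)=C/CBr | starting material
4 | 2-lithio-1,3-bis(methoxymethoxy)benzene | [Li]c1c(OCOC)cccc1OCOC | intermediate
5 | 2-geranyl-1,3-bis(methoxymethoxy)benzene | COCOc1cccc(OCOC)c1C/C=C(\C)CCC=C(C)C | intermediate
6 | 2-[4-geranyl-3,5-bis(methoxymethoxy)phenyl]-4,4,5,5-tetramethyl-1,3,2-dioxaborolane | COCOc1cc(B2OC(C)(C)C(C)(C)O2)cc(OCOC)c1C/C=C(\C)CCC=C(C)C | intermediate
7 | 4-geranyl-3,5-bis(methoxymethoxy)phenol | COCOc1cc(O)cc(OCOC)c1C/C=C(\C)CCC=C(C)C | intermediate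
8 | 2-bromo-4-geranyl-3,5-bis(methoxymethoxy)phenol | COCOc1cc(O)c(Br)c(OCOC)c1C/C=C(\C)CCC=C(C)C | intermediate
9 | [2-bromo-4-geranyl-3,5-bis(methoxymethoxy)phenoxy]trimethylsilane | COCOc1cc(O[Si](C)(C)C)c(Br)c(OCOC)c1C/C=C(\C)CCC=C(C)C | intermediate
10 | lithium 4-geranyl-3,5-bis(methoxymethoxy)-2-(trimethylsilyl)phenoxide | [Li+].[O-]c1cc(OCOC)c(C/C=C(\C)CCC=C(C)C)c(OCOC)c1[Si](C)(C)C | intermediate
11 | 4-geranyl-3,5-bis(methoxymethoxy)-2-(trimethylsilyl)phenyl trifluoromethanesulfonate | COCOc1cc(OS(=O)(=O)C(F)(F)F)c([Si](C)(C)C)c(OCOC)c1C/C=C(\C)CCC=C(C)C | intermediate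
12 | isovanillin | COc1ccc(C=O)cc1O | starting material
13 | 4-methoxy-3-(methoxymethoxy)benzaldehyde | COCOc1cc(C=O)ccc1OC | intermediate
14 | 4-ethynyl-1-methoxy-2-(methoxymethoxy)benzene | COCOc1cc(C#C)ccc1OC | intermediate
15 | lithium [4-methoxy-3-(methoxymethoxy)phenyl]acetylide | [Li]C#Cc1ccc(OC)c(OCOC)c1 | intermediate
16 | 3-[4-methoxy-3-(methoxymethoxy)phenyl]prop-2-ynoic acid | COCOc1cc(C#CC(=O)O)ccc1OC | intermediate
17 | 4-geranyl-3,5-bis(methoxymethoxy)benzyne | COCOC1=CC#CC(OCOC)=C1C/C=C(\C)CCC=C(C)C | intermediate
18 | caesium 4-geranyl-3,5-bis(methoxymethoxy)-2-{3-[4-methoxy-3-(methoxymethoxy)phenyl]prop-2-ynoyl}phenoxide | [Cs+].[O-]c1cc(OCOC)c(C/C=C(\C)CCC=C(C)C)c(OCOC)c1C(=O)C#Cc1ccc(OC)c(OCOC)c1 | intermediate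
19 | 6-geranyl-4'-methoxy-5,7,3'-tris(methoxymethoxy)flavone | COc1ccc(-c2cc(=O)c3c(cc(OCOC)c(C/C=C(\C)CCC=C(C)C)c3OCOC)o2)cc1OCOC | intermediate
20 | (2S)-4-[diethoxy(methyl)silyloxy]-6-geranyl-4'-methoxy-5,7,3'-tris(methoxymethoxy)flav-3-ene | COc1ccc([C@@H]2C=C(O[Si](C)(OCC)OCC)c3c(cc(OCOC)c(C/C=C(\C)CCC=C(C)C)c3OCOC)O2)cc1OCOC | intermediate
21 | (2S)-6-geranyl-4'-methoxy-5,7,3'-tris(methoxymethoxy)flavanone | COc1ccc([C@@H]2CC(=O)c3c(cc(OCOC)c(C/C=C(\C)CCC=C(C)C)c3OCOC)O2)cc1OCOC | intermediate
22 | (2S)-6-geranyl-5,7,3'-trihydroxy-4'-methoxyflavanone | COc1ccc([C@@H]2CC(=O)c3c(cc(O)c(C/C=C(\C)CCC=C(C)C)c3O)O2)cc1O | target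

**Totals and risks**

Total step count: 11. Longest linear sequence: 8 steps (steps 1–5, 9, 10, 11).

Step 10. What may go wrong: slow hydride transfer to the electron-rich vinylogous ester, poor facial selectivity at C2, further reduction of the C4 carbonyl, or β-elimination of the copper enolate that opens ring C. The fallback sets out from 13 and 11 and comes back at 21; it takes the acid partner at the alkene oxidation level and resolves C2. Aldehyde 13 is condensed with malonic acid (pyridine, cat. piperidine, 90 °C, Doebner–Knoevenagel) to (E)-3-[4-methoxy-3-(methoxymethoxy)phenyl]prop-2-enoic acid F1. F1 and 11 under CsF, THF, 125 °C should undergo the same aryne C–O insertion, now followed by oxa-Michael closure, to racemic 6-geranyl-4'-methoxy-5,7,3'-tris(methoxymethoxy)flavanone F2. Asymmetric transfer hydrogenation with RuCl(p-cymene)[(R,R)-TsDPEN] and HCO2H/Et3N, stopped a little past half conversion, should reduce the 2R ketone to the cis alcohol (2R,4R)-6-geranyl-4'-methoxy-5,7,3'-tris(methoxymethoxy)flavan-4-ol F3 and leave 21, which is separated and carried into step 11.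

Step 9. What may go wrong: protonation of the aryl anion before acyl transfer, thermal decarboxylation of the arylpropiolate, or competing 5-exo closure. The fallback sets out from 7 and 14 and comes back at 19; it replaces the aryne by a palladium-catalysed carbonylative annulation. Phenol 7 is iodinated (I2, NaHCO3, THF–H2O, 0 °C) to 4-geranyl-2-iodo-3,5-bis(methoxymethoxy)phenol F4. F4, alkyne 14 and CO (20 bar) with PdCl2(dppf) (3 mol %) in Et2NH at 120 °C should give the ortho-hydroxyaryl ynone by carbonylative Sonogashira coupling, which the amine closes 6-endo to flavone 19.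

Step 4. What may go wrong: attack of electrophilic bromine on the trisubstituted alkenes, or bromination at both ortho positions. The fallback sets out from 7 and comes back at 11; it installs silicon by carbamate-directed ortho-metalation and uses no halogen. Phenol 7 with isopropyl isocyanate (cat. Et3N, CH2Cl2) gives 4-geranyl-3,5-bis(methoxymethoxy)phenyl N-isopropylcarbamate F5. Temporary N-silylation in the flask (TBSOTf, TMEDA, Et2O), ortho-lithiation (n-BuLi, TMEDA, −78 °C) and TMSCl give, after work-up, 4-geranyl-3,5-bis(methoxymethoxy)-2-(trimethylsilyl)phenyl N-isopropylcarbamate F6. Carbamate cleavage with DBU and Et2NH (MeCN, 40 °C) followed by PhNTf2 in the same flask should give 11.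

**Further compounds**

F1 | step 10 | (E)-3-[4-methoxy-3-(methoxymethoxy)phenyl]prop-2-enoic acid | COCOc1cc(/C=C/C(=O)O)ccc1OC
F2 | step 10 | racemic 6-geranyl-4'-methoxy-5,7,3'-tris(methoxymethoxy)flavanone | COc1ccc(C2CC(=O)c3c(cc(OCOC)c(C/C=C(\C)CCC=C(C)C)c3OCOC)O2)cc1OCOC
F3 | step 10 | (2R,4R)-6-geranyl-4'-methoxy-5,7,3'-tris(methoxymethoxy)flavan-4-ol | COc1ccc([C@H]2C[C@@H](O)c3c(cc(OCOC)c(C/C=C(\C)CCC=C(C)C)c3OCOC)O2)cc1OCOC
F4 | step 9 | 4-geranyl-2-iodo-3,5-bis(methoxymethoxy)phenol | COCOc1cc(O)c(I)c(OCOC)c1C/C=C(\C)CCC=C(C)C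
F5 | step 4 | 4-geranyl-3,5-bis(methoxymethoxy)phenyl N-isopropylcarbamate | CC(C)NC(=O)Oc1cc(OCOC)c(C/C=C(\C)CCC=C(C)C)c(OCOC)c1
F6 | step 4 | 4-geranyl-3,5-bis(methoxymethoxy)-2-(trimethylsilyl)phenyl N-isopropylcarbamate | CC(C)NC(=O)Oc1cc(OCOC)c(C/C=C(\C)CCC=C(C)C)c(OCOC)c1[Si](C)(C)C
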